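The bicyclo[3.3.1]nonane-2,4,9-trione core is opened at the two 1,3-dicarbonyl bonds C1–C9 and C3–C4: bridgehead C5 then carries both C4 and C9 as a latent disubstituted malonate, and the C2 ketone keeps C1 and C3 as its two nucleophilic alpha carbons. The key step is a domino Dieckmann condensation that closes the cyclohexanone ring (C1, C9, C5–C8) and the enolised trione ring (C1–C5, C9) of an acyclic triketo diester in one operation, setting C1 and C5 from the lone C7 stereocentre. The precursor is a dimethyl malonate bearing a prenyl group and a chain with C7, the C8 gem-dimethyl carbon and a C1-acylated beta-diketone.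

Key step: step 13

Remark: core atoms are numbered C1 (acyl-bearing bridgehead), C2 (ketone), C3, C4 (enol carbon), C5 (prenylated bridgehead), C6, C7, C8 (gem-dimethyl carbon) and C9 (bridging ketone), also in the open-chain precursors; open-chain 1,3-diketones are drawn as keto forms (epimeric at C1), and the target as the enol tautomer shown, which equilibrates with its C2-enol form.

Step 1
Reactants: 1 3,3-dimethylpent-4-enoic acid; 2 (S)-4-benzyloxazolidin-2-one
Product: 4 (S)-4-benzyl-3-(3,3-dimethylpent-4-enoyl)oxazolidin-2-one, via mixed pivalic anhydride 3 (not isolated)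
Conditions: t-BuCOCl, Et3N, THF, −20 °C; then LiCl, 2, −20 °C to rt
Reagents that add atoms: pivaloyl chloride CC(C)(C)C(=O)Cl (its acyl group stays only in intermediate 3)
Why: Mixed-anhydride N-acylation of the oxazolidinone should give the imide cleanly; no stereocentre is formed.

Step 2
Reactants: 4 (S)-4-benzyl-3-(3,3-dimethylpent-4-enoyl)oxazolidin-2-one; 5 1-bromo-3-methylbut-2-ene (prenyl bromide)
Product: 6 (S)-4-benzyl-3-[(S)-3,3-dimethyl-2-(3-methylbut-2-en-1-yl)pent-4-enoyl]oxazolidin-2-one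
Conditions: NaN(SiMe3)2, THF, −78 °C; then 5, −78 to −20 °C
Reagents that add atoms: none
Why: Evans asymmetric alkylation: the chelated Z-enolate is prenylated on the face opposite the benzyl group, which sets the future C7 centre (S in the imide, the same spatial arrangement as 7R in the target).

Step 3
Reactants: 6 (S)-4-benzyl-3-[(S)-3,3-dimethyl-2-(3-methylbut-2-en-1-yl)pent-4-enoyl]oxazolidin-2-one
Product: 7 (S)-3,3-dimethyl-2-(3-methylbut-2-en-1-yl)pent-4-en-1-ol
Conditions: LiBH4, H2O (1 equiv), Et2O, 0 °C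
Reagents that add atoms: none
Why: Reductive cleavage of the exocyclic imide carbonyl should release the primary alcohol and the auxiliary without touching the alkenes or the C7 centre.

Step 4
Reactants: 8 dimethyl malonate; 5 1-bromo-3-methylbut-2-ene
Product: 9 dimethyl 2-(3-methylbut-2-en-1-yl)malonate
Conditions: NaH, THF, 0 °C to rt (8 in excess)
Reagents that add atoms: none
Why: Malonic ester alkylation (SN2) with an allylic bromide; excess malonate should suppress dialkylation.

Step 5
Reactants: 7 (S)-3,3-dimethyl-2-(3-methylbut-2-en-1-yl)pent-4-en-1-ol; 9 dimethyl 2-(3-methylbut-2-en-1-yl)malonate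
Product: 11 dimethyl 2-[(R)-3,3-dimethyl-2-(3-methylbut-2-en-1-yl)pent-4-en-1-yl]-2-(3-methylbut-2-en-1-yl)malonate, via primary triflate 10 (not isolated)
Conditions: Tf2O, pyridine, CH2Cl2, −78 to −20 °C; then sodium enolate of 9 (NaH), THF/DMF, 0 °C to rt
Reagents that add atoms: triflic anhydride O=S(=O)(OS(=O)(=O)C(F)(F)F)C(F)(F)F (its triflyl group stays only in intermediate 10)
Why: SN2 displacement of the primary triflate by the soft tertiary malonate anion should form the C5–C6 bond and the quaternary, still prochiral C5; the C7 centre is not involved.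

Step 6
Reactants: 11 dimethyl 2-[(R)-3,3-dimethyl-2-(3-methylbut-2-en-1-yl)pent-4-en-1-yl]-2-(3-methylbut-2-en-1-yl)malonate
Product: 12 dimethyl 2-[(R)-3,3-dimethyl-2-(3-methylbut-2-en-1-yl)-5-oxopentyl]-2-(3-methylbut-2-en-1-yl)malonate
Conditions: PdCl2(PhCN)2, CuCl2·2H2O, AgNO2 (all catalytic), t-BuOH/MeNO2, O2 (1 atm), rt
Reagents that add atoms: dioxygen O=O
Why: Nitrite-modified, aldehyde-selective Wacker oxidation: the allylic quaternary carbon C8 directs oxygen to the terminal carbon (the future C2), and the trisubstituted prenyl alkenes should be inert to the divalent palladium catalyst.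

Step 7
Reactants: 13 2-methylpent-4-yn-2-ol
Product: 14 trimethyl[(2-methylpent-4-yn-2-yl)oxy]silane
Conditions: Me3SiCl, imidazole, CH2Cl2, 0 °C to rt
Reagents that add atoms: chlorotrimethylsilane C[Si](C)(C)Cl
Why: Silylation masks the tertiary hydroxyl group for the organometallic and enolate steps; a trimethylsilyl ether of a tertiary alcohol should survive buffered work-ups.

Step 8
Reactants: 12 dimethyl 2-[(R)-3,3-dimethyl-2-(3-methylbut-2-en-1-yl)-5-oxopentyl]-2-(3-methylbut-2-en-1-yl)malonate; 14 trimethyl[(2-methylpent-4-yn-2-yl)oxy]silane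
Product: 17 dimethyl 2-[(2R,6E)-5-hydroxy-3,3,9-trimethyl-2-(3-methylbut-2-en-1-yl)-9-(trimethylsilyloxy)dec-6-en-1-yl]-2-(3-methylbut-2-en-1-yl)malonate (both C5 epimers), via E-alkenylzirconocene chloride 15 (not isolated), via E-alkenyl(methyl)zinc 16 (not isolated)
Conditions: Cp2Zr(H)Cl, CH2Cl2, rt; Me2Zn, toluene, −65 °C; then 12, 0 °C; aq. NH4Cl
Reagents that add atoms: Cp2Zr(H)Cl [H][Zr](Cl)(C1C=CC=C1)C1C=CC=C1 (zirconocene unit only in intermediate 15); dimethylzinc C[Zn]C (methylzinc unit only in intermediate 16)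
Why: Syn, anti-Markovnikov hydrozirconation of the terminal alkyne gives the E-alkenyl metal, and zinc transmetalation allows 1,2-addition to the aldehyde while the hindered methyl esters are spared; the carbinol centre is formed without control because step 9 oxidises it.

Step 9
Reactants: 17 dimethyl 2-[(2R,6E)-5-hydroxy-3,3,9-trimethyl-2-(3-methylbut-2-en-1-yl)-9-(trimethylsilyloxy)dec-6-en-1-yl]-2-(3-methylbut-2-en-1-yl)malonate
Product: 18 dimethyl 2-[(2R,6E)-3,3,9-trimethyl-2-(3-methylbut-2-en-1-yl)-5-oxo-9-(trimethylsilyloxy)dec-6-en-1-yl]-2-(3-methylbut-2-en-1-yl)malonate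
Conditions: Dess–Martin periodinane, NaHCO3, CH2Cl2, 0 °C to rt
Reagents that add atoms: none
Why: Dess–Martin oxidation of the allylic alcohol gives the E-enone, in which C3 is sp2, so that C1 is the only kinetically enolisable alpha position of the C2 ketone.

Step 10
Reactants: 19 (R)-2-methylbutanoic acid
Product: 20 (R)-1-(1H-benzotriazol-1-yl)-2-methylbutan-1-one
Conditions: 1H-benzotriazole, DCC, CH2Cl2, 0 °C to rt
Reagents that add atoms: 1H-benzotriazole c1ccc2[nH]nnc2c1
Why: Carbodiimide coupling gives a neutral, storable N-acylbenzotriazole without base, hence without ketene formation or loss of the alpha stereocentre.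

Step 11
Reactants: 18 dimethyl 2-[(2R,6E)-3,3,9-trimethyl-2-(3-methylbut-2-en-1-yl)-5-oxo-9-(trimethylsilyloxy)dec-6-en-1-yl]-2-(3-methylbut-2-en-1-yl)malonate; 20 (R)-1-(1H-benzotriazol-1-yl)-2-methylbutan-1-one
Product: 21 dimethyl 2-[(2R,6E)-3,3,9-trimethyl-4-[(R)-2-methylbutanoyl]-2-(3-methylbut-2-en-1-yl)-5-oxo-9-(trimethylsilyloxy)dec-6-en-1-yl]-2-(3-methylbut-2-en-1-yl)malonate (C4 epimers)
Conditions: LiN(SiMe3)2 (2.2 equiv), THF, −78 °C; then 20, −78 to −40 °C; aq. NH4Cl
Reagents that add atoms: none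
Why: Kinetic alpha-prime deprotonation of the enone gives the cross-conjugated lithium enolate at C1 only, and its C-acylation by the N-acylbenzotriazole (crossed Claisen condensation) installs the 2-methylbutanoyl group; the second equivalent of base stores the product as its diketonate, and C1 is a stereorandom, enolisable centre.

Step 12
Reactants: 21 dimethyl 2-[(2R,6E)-3,3,9-trimethyl-4-[(R)-2-methylbutanoyl]-2-(3-methylbut-2-en-1-yl)-5-oxo-9-(trimethylsilyloxy)dec-6-en-1-yl]-2-(3-methylbut-2-en-1-yl)malonate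
Product: 22 dimethyl 2-[(2R)-3,3,9-trimethyl-4-[(R)-2-methylbutanoyl]-2-(3-methylbut-2-en-1-yl)-5-oxo-9-(trimethylsilyloxy)decyl]-2-(3-methylbut-2-en-1-yl)malonate
Conditions: H2 (1 atm), RhCl(PPh3)3 (cat.), benzene, rt
Reagents that add atoms: none
Why: Homogeneous hydrogenation with RhCl(PPh3)3 should reduce the disubstituted enone alkene and leave the two trisubstituted prenyl alkenes untouched, which frees C3 as an sp3 nucleophilic carbon for the key step.

Step 13
Reactants: 22 dimethyl 2-[(2R)-3,3,9-trimethyl-4-[(R)-2-methylbutanoyl]-2-(3-methylbut-2-en-1-yl)-5-oxo-9-(trimethylsilyloxy)decyl]-2-(3-methylbut-2-en-1-yl)malonate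
Product: 26 (1S,5S,7R)-4-hydroxy-3-(3-hydroxy-3-methylbutyl)-8,8-dimethyl-1-[(R)-2-methylbutanoyl]-5,7-bis(3-methylbut-2-en-1-yl)bicyclo[3.3.1]non-3-ene-2,9-dione (target), via bis(S-ethyl thioester) 23 (not isolated), via monocyclic triketone thioester 24 (not isolated), via bicyclic trimethylsilyl ether 25 (not isolated)
Conditions: Me2AlSEt (6 equiv, from AlMe3 and EtSH), toluene/THF, 0 to 60 °C; then 1 M HCl, THF, 0 °C to rt
Reagents that add atoms: dimethylaluminium ethanethiolate CCS[Al](C)C (its ethylthio groups stay only in intermediates 23 and 24)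
Why: Me2AlSEt converts the 1,3-diketone into its aluminium enolate and both methyl esters into S-ethyl thioesters (23); the enolate carbon C1 acylates one thioester (bond C1–C9, cyclohexanone 24), thiolate-assisted enolisation of the C2 ketone towards C3 and attack on the remaining thioester then forms bond C3–C4, and the new enolisable C2–C3–C4 diketone is trapped as its aluminium chelate, which pulls the reversible sequence forward. The closest known reaction type is the Dieckmann (intramolecular Claisen) condensation of ketone enolates with thioesters under soft enolisation, run as a domino process of the kind known to assemble bicyclo[3.3.1]nonane-2,4,9-trione cores from open-chain keto diesters. The cyclohexanone ring (C1, C9, C5, C6, C7, C8) closes in a 6-(enolexo)-exo-trig mode through a chair with the C7 prenyl group equatorial, and the trione ring (C1, C2, C3, C4, C5, C9) closes in a 6-(enolendo)-exo-trig mode between the 1,3-diaxial C2 acyl and C4 thioester groups. C7 is the controlling element for both new stereocentres: with its prenyl group equatorial, only the monocycle whose C5 thioester and C1 acyl arm are cis-diaxial can close the second ring, so prochiral C5 and C1 should be set as the 7-exo isomer while mis-closed monocycles revert by retro-Claisen cleavage. The step needs C1 rather than C3 or the alpha carbon of the 2-methylbutanoyl group to attack first, which the substrate secures because C1 is the only doubly activated carbon and the other two would have to form eight-membered rings; the 2-methylbutanoyl stereocentre should survive because its ketone lies outside the chelated enolate and is flanked by quaternary C1. Acidic work-up frees the enol from aluminium and cleaves the tertiary trimethylsilyl ether.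

Compound list

1 | 3,3-dimethylpent-4-enoic acid | C=CC(C)(C)CC(=O)O | starting material
2 | (S)-4-benzyloxazolidin-2-one | O=C1N[C@@H](Cc2ccccc2)CO1 | starting material
3 | 3,3-dimethylpent-4-enoic pivalic anhydride | C=CC(C)(C)CC(=O)OC(=O)C(C)(C)C | intermediate (not isolated)
4 | (S)-4-benzyl-3-(3,3-dimethylpent-4-enoyl)oxazolidin-2-one | C=CC(C)(C)CC(=O)N1[C@@H](Cc2ccccc2)COC1=O | intermediate
5 | 1-bromo-3-methylbut-2-ene (prenyl bromide) | CC(C)=CCBr | starting material
6 | (S)-4-benzyl-3-[(S)-3,3-dimethyl-2-(3-methylbut-2-en-1-yl)pent-4-enoyl]oxazolidin-2-one | C=CC(C)(C)[C@H](CC=C(C)C)C(=O)N1[C@@H](Cc2ccccc2)COC1=O | intermediate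
7 | (S)-3,3-dimethyl-2-(3-methylbut-2-en-1-yl)pent-4-en-1-ol | C=CC(C)(C)[C@H](CC=C(C)C)CO | intermediate
8 | dimethyl malonate | COC(=O)CC(=O)OC | starting material
9 | dimethyl 2-(3-methylbut-2-en-1-yl)malonate | COC(=O)C(CC=C(C)C)C(=O)OC | intermediate
10 | (S)-3,3-dimethyl-2-(3-methylbut-2-en-1-yl)pent-4-en-1-yl trifluoromethanesulfonate | C=CC(C)(C)[C@H](CC=C(C)C)COS(=O)(=O)C(F)(F)F | intermediate (not isolated)
11 | dimethyl 2-[(R)-3,3-dimethyl-2-(3-methylbut-2-en-1-yl)pent-4-en-1-yl]-2-(3-methylbut-2-en-1-yl)malonate | C=CC(C)(C)[C@H](CC=C(C)C)CC(CC=C(C)C)(C(=O)OC)C(=O)OC | intermediate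
12 | dimethyl 2-[(R)-3,3-dimethyl-2-(3-methylbut-2-en-1-yl)-5-oxopentyl]-2-(3-methylbut-2-en-1-yl)malonate | O=CCC(C)(C)[C@H](CC=C(C)C)CC(CC=C(C)C)(C(=O)OC)C(=O)OC | intermediate
13 | 2-methylpent-4-yn-2-ol | C#CCC(C)(C)O | starting material
14 | trimethyl[(2-methylpent-4-yn-2-yl)oxy]silane | C#CCC(C)(C)O[Si](C)(C)C | intermediate
15 | chlorobis(cyclopentadienyl)[(E)-4-methyl-4-(trimethylsilyloxy)pent-1-en-1-yl]zirconium | C[Si](C)(C)OC(C)(C)C/C=C/[Zr](Cl)(C1C=CC=C1)C1C=CC=C1 | intermediate (not isolated)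
16 | methyl[(E)-4-methyl-4-(trimethylsilyloxy)pent-1-en-1-yl]zinc | C[Si](C)(C)OC(C)(C)C/C=C/[Zn]C | intermediate (not isolated)
17 | dimethyl 2-[(2R,6E)-5-hydroxy-3,3,9-trimethyl-2-(3-methylbut-2-en-1-yl)-9-(trimethylsilyloxy)dec-6-en-1-yl]-2-(3-methylbut-2-en-1-yl)malonate (C5 epimers) | C[Si](C)(C)OC(C)(C)C/C=C/C(O)CC(C)(C)[C@H](CC=C(C)C)CC(CC=C(C)C)(C(=O)OC)C(=O)OC | intermediate
18 | dimethyl 2-[(2R,6E)-3,3,9-trimethyl-2-(3-methylbut-2-en-1-yl)-5-oxo-9-(trimethylsilyloxy)dec-6-en-1-yl]-2-(3-methylbut-2-en-1-yl)malonate | C[Si](C)(C)OC(C)(C)C/C=C/C(=O)CC(C)(C)[C@H](CC=C(C)C)CC(CC=C(C)C)(C(=O)OC)C(=O)OC | intermediate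
19 | (R)-2-methylbutanoic acid | CC[C@@H](C)C(=O)O | starting material
20 | (R)-1-(1H-benzotriazol-1-yl)-2-methylbutan-1-one | CC[C@@H](C)C(=O)n1nnc2ccccc12 | intermediate
21 | dimethyl 2-[(2R,6E)-3,3,9-trimethyl-4-[(R)-2-methylbutanoyl]-2-(3-methylbut-2-en-1-yl)-5-oxo-9-(trimethylsilyloxy)dec-6-en-1-yl]-2-(3-methylbut-2-en-1-yl)malonate (C4 epimers) | CC[C@@H](C)C(=O)C(C(=O)/C=C/CC(C)(C)O[Si](C)(C)C)C(C)(C)[C@H](CC=C(C)C)CC(CC=C(C)C)(C(=O)OC)C(=O)OC | intermediate
22 | dimethyl 2-[(2R)-3,3,9-trimethyl-4-[(R)-2-methylbutanoyl]-2-(3-methylbut-2-en-1-yl)-5-oxo-9-(trimethylsilyloxy)decyl]-2-(3-methylbut-2-en-1-yl)malonate (C4 epimers) | CC[C@@H](C)C(=O)C(C(=O)CCCC(C)(C)O[Si](C)(C)C)C(C)(C)[C@H](CC=C(C)C)CC(CC=C(C)C)(C(=O)OC)C(=O)OC | intermediate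
23 | S,S-diethyl bis(thioester) analogue of 22 (both CO2Me replaced by C(=O)SEt) | CC[C@@H](C)C(=O)C(C(=O)CCCC(C)(C)O[Si](C)(C)C)C(C)(C)[C@H](CC=C(C)C)CC(CC=C(C)C)(C(=O)SCC)C(=O)SCC | intermediate (not isolated)
24 | S-ethyl 4,4-dimethyl-3-[(R)-2-methylbutanoyl]-3-[5-methyl-5-(trimethylsilyloxy)hexanoyl]-1,5-bis(3-methylbut-2-en-1-yl)-2-oxocyclohexane-1-carbothioate (thioester and hexanoyl group cis-diaxial, both prenyl groups equatorial, absolute configuration as in 26) | CC[C@@H](C)C(=O)[C@@]1(C(=O)CCCC(C)(C)O[Si](C)(C)C)C(=O)[C@](CC=C(C)C)(C(=O)SCC)C[C@@H](CC=C(C)C)C1(C)C | intermediate (not isolated)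
25 | (1S,5S,7R)-4-hydroxy-8,8-dimethyl-1-[(R)-2-methylbutanoyl]-5,7-bis(3-methylbut-2-en-1-yl)-3-[3-methyl-3-(trimethylsilyloxy)butyl]bicyclo[3.3.1]non-3-ene-2,9-dione | CC[C@@H](C)C(=O)[C@]12C(=O)C(CCC(C)(C)O[Si](C)(C)C)=C(O)[C@](CC=C(C)C)(C[C@@H](CC=C(C)C)C1(C)C)C2=O | intermediate (not isolated)
26 | (1S,5S,7R)-4-hydroxy-3-(3-hydroxy-3-methylbutyl)-8,8-dimethyl-1-[(R)-2-methylbutanoyl]-5,7-bis(3-methylbut-2-en-1-yl)bicyclo[3.3.1]non-3-ene-2,9-dione | CC[C@@H](C)C(=O)[C@]12C(=O)C(CCC(C)(C)O)=C(O)[C@](CC=C(C)C)(C[C@@H](CC=C(C)C)C1(C)C)C2=O | target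

Total step count: 13. Longest linear sequence: 10 steps (steps 1, 2, 3, 5, 6, 8, 9, 11, 12, 13).

Steps most likely to fail

Step 13 (key step). The domino closure may stall at the first C-acylation, because C1 must become quaternary between the C8 gem-dimethyl carbon and two acyl groups, or the 2-methylbutanoyl alpha centre may epimerise while the thiolate enolises ketones. The fallback moves the acyl transfer behind the ring formation. It sets out from enone 18, which is hydrogenated (H2, RhCl(PPh3)3) to the saturated ketone F1. The same Me2AlSEt domino Dieckmann condensation, now with an unsubstituted C1 methylene, followed by work-up with aqueous potassium sodium tartrate, should give the C1–H bicyclic trione F2. Me3SiCHN2 in MeOH/toluene should give the 4-methoxy vinylogous ester F3 together with its 2-methoxy regioisomer F4, which LiOH returns to F2. Bridgehead deprotonation of F3 at C1 with lithium 2,2,6,6-tetramethylpiperidide (THF, −78 °C) and acylation with 20 should give F5. LiCl in DMSO at 120 °C then cleaves the methyl ether and returns to the route at 25, which the acidic work-up of step 13 converts into 26.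

Step 11. C-acylation at the neopentyl-type C1 may lose out to O-acylation of the hindered enolate, and excess base may erode the alpha centre of the acyl donor. The fallback replaces direct acylation by aldol addition and oxidation. It sets out from 18 and 19: acid 19 is converted into its N-methoxy-N-methylamide F6 (MeNHOMe·HCl, EDC) and reduced (LiAlH4, −78 °C) to (R)-2-methylbutanal F7, which is used at once. The lithium enolate of 18 (LiN(SiMe3)2, −78 °C) adds to F7 to give the beta-hydroxy ketone F8, and Dess–Martin oxidation returns to the route at 21.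

Step 5. Displacement at C6 may be slow because a tertiary malonate anion meets a beta-branched electrophile, so that elimination or alkene participation in the triflate competes. The fallback reverses the order of the two malonate alkylations. It sets out from 7: Appel iodination (I2, PPh3, imidazole) gives the iodide F9. The small anion of dimethyl malonate 8 (NaH, DMF, 60 °C, excess 8) displaces iodide to give the monoalkyl malonate F10. NaH and prenyl bromide 5 then return to the route at 11.

Further compounds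

F1 | step 13 | dimethyl 2-[(2R)-3,3,9-trimethyl-2-(3-methylbut-2-en-1-yl)-5-oxo-9-(trimethylsilyloxy)decyl]-2-(3-methylbut-2-en-1-yl)malonate | C[Si](C)(C)OC(C)(C)CCCC(=O)CC(C)(C)[C@H](CC=C(C)C)CC(CC=C(C)C)(C(=O)OC)C(=O)OC
F2 | step 13 | (1R,5S,7R)-4-hydroxy-8,8-dimethyl-5,7-bis(3-methylbut-2-en-1-yl)-3-[3-methyl-3-(trimethylsilyloxy)butyl]bicyclo[3.3.1]non-3-ene-2,9-dione | [C@H]12C(=O)C(CCC(C)(C)O[Si](C)(C)C)=C(O)[C@](CC=C(C)C)(C[C@@H](CC=C(C)C)C1(C)C)C2=O
F3 | step 13 | (1R,5S,7R)-4-methoxy-8,8-dimethyl-5,7-bis(3-methylbut-2-en-1-yl)-3-[3-methyl-3-(trimethylsilyloxy)butyl]bicyclo[3.3.1]non-3-ene-2,9-dione | [C@H]12C(=O)C(CCC(C)(C)O[Si](C)(C)C)=C(OC)[C@](CC=C(C)C)(C[C@@H](CC=C(C)C)C1(C)C)C2=O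
F4 | step 13 | (1R,5R,7R)-2-methoxy-8,8-dimethyl-5,7-bis(3-methylbut-2-en-1-yl)-3-[3-methyl-3-(trimethylsilyloxy)butyl]bicyclo[3.3.1]non-2-ene-4,9-dione | [C@H]12C(OC)=C(CCC(C)(C)O[Si](C)(C)C)C(=O)[C@](CC=C(C)C)(C[C@@H](CC=C(C)C)C1(C)C)C2=O
F5 | step 13 | (1S,5S,7R)-4-methoxy-8,8-dimethyl-1-[(R)-2-methylbutanoyl]-5,7-bis(3-methylbut-2-en-1-yl)-3-[3-methyl-3-(trimethylsilyloxy)butyl]bicyclo[3.3.1]non-3-ene-2,9-dione | CC[C@@H](C)C(=O)[C@]12C(=O)C(CCC(C)(C)O[Si](C)(C)C)=C(OC)[C@](CC=C(C)C)(C[C@@H](CC=C(C)C)C1(C)C)C2=O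
F6 | step 11 | (R)-N-methoxy-N,2-dimethylbutanamide | CC[C@@H](C)C(=O)N(C)OC
F7 | step 11 | (R)-2-methylbutanal | CC[C@@H](C)C=O
F8 | step 11 | beta-hydroxy ketone: the analogue of 21 in which the 2-methylbutanoyl carbonyl is a secondary alcohol (carbinol epimers) | CC[C@@H](C)C(O)C(C(=O)/C=C/CC(C)(C)O[Si](C)(C)C)C(C)(C)[C@H](CC=C(C)C)CC(CC=C(C)C)(C(=O)OC)C(=O)OC
F9 | step 5 | (S)-3-(iodomethyl)-4,4,7-trimethylocta-1,6-diene (the primary iodide of 7) | C=CC(C)(C)[C@H](CC=C(C)C)CI
F10 | step 5 | dimethyl 2-[(R)-3,3-dimethyl-2-(3-methylbut-2-en-1-yl)pent-4-en-1-yl]malonate | C=CC(C)(C)[C@H](CC=C(C)C)CC(C(=O)OC)C(=O)OC
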